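## The problem

The target 23 is an achiral tetracycle. A 7-hydroxy-5-methylchromone (rings A and B) carries at C2 a resorcinol-type benzene ring (ring C, oxygens at C2' and C4'). C6' of ring C is linked through one CH2 group to C6 of a 4-hydroxy-2-pyrone (ring D).

There is no stereocentre and no isolable atropisomer, so nothing can be steered by an existing stereoelement; the difficulty is purely constitutional. Ring C is 1,2,3,5-tetrasubstituted, with the chromone flanked by an oxygen on one side and the CH2 arm on the other. The C2–C1' bond is therefore doubly ortho-substituted, which makes late aryl–chromone couplings or Claisen condensations of a 2,6-disubstituted benzoate unattractive.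

Several groups will not survive rough treatment:
- the 4-hydroxy-2-pyrone, a vinylogous acid whose lactone opens with hydroxide or alkoxide;
- the chromone, which accepts nucleophiles at C2 and ring-opens in strong aqueous base;
- the CH2 group between ring C and ring D, which is doubly activated and acidic;
- four free hydroxyls that cannot pass unprotected through organometallic or high-temperature steps.

The feature that allows a short synthesis is a hidden repeat. The atoms C3'–C4'(O)–C5'–C6'–CH2 of ring C show the same pattern as C3–C4(O)–C5–C6–CH2 of ring D. A symmetric dipyronylmethane (10) therefore already holds four of the six ring C carbons, the C4' oxygen and the CH2 arm. Only C1' and C2' are missing, and they can come from an alkyne attached to the chromone.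

## Retrosynthesis

**23 to 22.** The three O–CH3 bonds (chromone C7–O, ring C C4'–O, pyrone C4–O) are cut last. Methyl is forced on the pyrone oxygen, because the diene of the key step must be an enol ether and a free hydroxypyrone (pKa about 5) would protonate a C–B bond. Through the key step the same methyl becomes the C4' ether. Using methyl on C7 as well lets one Lewis acid finish the synthesis. The forward reaction must cleave two aryl ethers and a vinylogous ester without harming lactone or chromone.

**22 to 21.** The C2'–O bond is traced back to a C2'–B bond. Boron is preferred to an oxygen carried on the alkyne (ynol ethers of this type are not stable enough) and to a late C–H hydroxylation (no directing group points at C2'). The forward step is a mild peroxide oxidation with retention of position, so the free 2'-hydroxyl appears only one step before the end and needs no protecting group.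

**21 to 19 and 10.** Ring C is opened at C2'–C3' and C1'–C6', with CO2 added back across C3' and C6'. This gives the alkynylboronate 19 and the symmetric bis-pyrone 10, fragments of 19 and 13 carbons. The neighbouring cut of ring C (C1'–C2' and C5'–C6') needs an alkyne with a CH2 between triple bond and pyrone, which isomerises easily to an allene. A cut at the C2–C1' bond would demand a hindered coupling. The chosen cut asks the forward reaction for regiocontrol only, since 10 is symmetric, and for an alkyne that tolerates about 180 °C.

**10 to 4, 3 and 1.** Ring D is grown on the methyl group of commercial pyrone 4.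
- Methyl ether 10 comes from hydroxypyrone 9.
- The lactone C–O bond of 9 is opened to the 3,5-dioxo ester 8.
- The C4–C5 bond of 8 is cut to the acid chloride 6 (from acid 5, made by carboxylating 4) and the four-carbon bis(silyl enol ether) 3, made in two steps from methyl acetoacetate 1 via 2.
- A strongly basic acetoacetate dianion was rejected as the nucleophile. The CH2 of any pyronylacetic acid derivative is doubly activated, and a dianion would deprotonate it instead of being acylated. The neutral diene 3 avoids this.

**19 to 17.** The C(sp)–B bond is cut to the terminal alkyne 18, and its C–H to the C–Si bond of 17. Boron is put on last because an alkynylboronate would not survive the base and acid of chromone formation. The forward step needs a base that removes the alkyne proton without adding to the chromone.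

**17 to 14 and 15.** The chromone is opened at O1–C2 to the diketone 16, and the C3–C2 bond of 16 is cut to the acetophenone 14 and the commercial silyl ynoate 15. This two-step Claisen and cyclodehydration route is three or four steps shorter than routes through a chromone-2-carboxylate and an aldehyde homologation. The silyl cap protects the acidic alkyne proton and shields the ynoate β-carbon from conjugate addition.

**14 to 11.** Removing the methyl ether gives 13, and removing the acetyl group gives orcinol 11. The forward steps use two well-known selectivities: acylation of orcinol para to a hydroxyl, and methylation of the hydroxyl that is not hydrogen-bonded to the ketone.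

## Roads not taken

**Alternative 1:** Ring A is cut at C4a–C8a and C5–C6. The diynone A1 would react with the Brassard-type diene A2 at its methyl-substituted triple bond; loss of methanol would give the ortho-hydroxyaryl ynone A3, which then has to close 6-endo to the chromone.
- *Merits:* additions of such dienes to ynones have well-founded regiochemistry, firmer than the orientation the chosen plan has to win. The phenol is freed exactly where the chromone oxygen is needed. No boron chemistry is involved.
- *Weak points:* the elaborate step builds ring A, the one ring that orcinol supplies for nothing. Ring C, with its CH2-pyrone arm and an ortho alkyne, must first be made by a long linear sequence. A1 has two ynone triple bonds, the hydrolytically fragile A2 is spent on an advanced intermediate, and the closure of A3 can also go 5-exo to an aurone.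
- *Comparison:* the chosen plan sets convergence against the surer regiochemistry of this road. Two fragments of six steps each are joined, and the cycloaddition creates the crowded ring C itself.

**Alternative 2:** Only C–O bonds are cut, O1–C2 of the chromone and O–C6 of the pyrone. The precursor A4 would be treated with Ph3PAuCl and AgSbF6. The phenol adds to the aryl ynone, and the tert-butyl ester carbonyl adds to the keto ynoate with loss of isobutene, giving A5.
- *Merits:* the reaction is catalytic and runs near room temperature. Two heterocycles close in one operation, and the pyrone hydroxyl emerges free. As a single reaction it is probably more dependable than a cycloaddition at 180 °C.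
- *Weak points:* no carbon–carbon bond of the skeleton is formed, so the whole substitution problem of ring C is moved into the synthesis of A4. A4 has two different alkynyl chains on adjacent ring positions. Its CH2 group, both benzylic and propargylic next to an ynone, is prone to allene formation. Its β-keto ester and its free phenol beside an ynone may cyclise prematurely or 5-exo.
- *Comparison:* the chosen plan answers with a key step that forms two skeletal bonds and a ring from fragments that are each easy to make and to store.

**Alternative 3:** Ring C is cut at C1'–C2' and C5'–C6'. The 2-alkynylchromone A6 would take up the diene A2, and loss of methanol would give the phenol A7, which has the constitution of compound 22.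
- *Merits:* this is the closest relative of the chosen plan and on paper the shorter one. The 2'-hydroxyl arrives free, so borylation and oxidation (two steps) and the water-sensitive alkynylboronate are avoided. The nucleophilic diene terminus meets the β-carbon of the chromone-activated alkyne, a well-matched polarisation.
- *Weak points:* the CH2 group of A6 sits between a triple bond and a pyrone and should isomerise to the conjugated allene with traces of base or on heating. A6 needs its own unsymmetrical synthesis from a propargyl pyrone. A2 adds sluggishly to internal, only vinylogously activated alkynes and decomposes at the temperatures this would need.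
- *Comparison:* the chosen plan sets the robust symmetric diene 10 against this, where the same CH2 is flanked by two pyrone rings. Its dienophile 19 has no propargylic hydrogens, and it pays with two extra steps and an open regiochemical question.

Key step: step 13

Remark on the chemistry: 2, 3 and 7 are mixtures of double-bond isomers that converge in step 4. 20 is racemic and drawn as one enantiomer. Lithium enolates, the lithium acetylide and its borate complex are treated as salts of the numbered compounds and carry no numbers of their own.

## Route

Step 1
Reactants: 1 methyl acetoacetate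
Product: 2 methyl 3-(trimethylsilyloxy)but-2-enoate
Conditions: Me3SiCl, Et3N, hexane, rt
Reagents that add atoms: chlorotrimethylsilane, C[Si](C)(C)Cl
Why: O-silylation of the enol of the β-keto ester (silyl enol ether formation); the isomer mixture is of no consequence because the geometry is erased in step 4.

Step 2
Reactants: 2 methyl 3-(trimethylsilyloxy)but-2-enoate
Product: 3 1-methoxy-1,3-bis(trimethylsilyloxy)buta-1,3-diene
Conditions: LiN(iPr)2, THF, −78 °C; Me3SiCl, −78 °C → rt
Reagents that add atoms: chlorotrimethylsilane, C[Si](C)(C)Cl
Why: Deprotonation of the ester to its enolate and O-silylation give the 1,3-bis(silyl enol ether) (standard preparation of Chan's diene), a neutral equivalent of the acetoacetate dianion.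

Step 3
Reactants: 4 4-methoxy-6-methyl-2H-pyran-2-one
Product: 5 (4-methoxy-2-oxo-2H-pyran-6-yl)acetic acid
Conditions: LiN(iPr)2, THF, −78 °C; CO2 (excess), −78 °C; 1 M HCl, 0 °C
Reagents that add atoms: carbon dioxide, O=C=O
Why: Lateral (vinylogous) lithiation of the 6-methyl group of 4-methoxy-2-pyrones at low temperature followed by carboxylation; the anion is transferred onto excess CO2 to limit proton exchange with the more acidic product, and the acid is kept cold because it can decarboxylate on heating.

Step 4
Reactants: 5 (4-methoxy-2-oxo-2H-pyran-6-yl)acetic acid; 3 1-methoxy-1,3-bis(trimethylsilyloxy)buta-1,3-diene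
Product: 8 methyl 6-(4-methoxy-2-oxo-2H-pyran-6-yl)-3,5-dioxohexanoate, via acid chloride 6 (not isolated), via silyl enol ether 7 (not isolated)
Conditions: (COCl)2, DMF (cat.), CH2Cl2, 0 °C → rt, evaporate; 3, CH2Cl2, −78 °C → rt; 1 M HCl
Reagents that add atoms: none
Why: Acid chloride formation followed by uncatalysed γ-selective C-acylation of the bis(silyl enol ether) (Mukaiyama-type acylation of Chan's diene) builds the 3,5-dioxo ester without any base, so the doubly activated CH2 of 6 is not deprotonated; aqueous acid hydrolyses the silyl enol ether 7.

Step 5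
Reactants: 8 methyl 6-(4-methoxy-2-oxo-2H-pyran-6-yl)-3,5-dioxohexanoate
Product: 9 4-hydroxy-6-[(4-methoxy-2-oxo-2H-pyran-6-yl)methyl]-2H-pyran-2-one
Conditions: DBU, toluene, rt; 1 M HCl
Reagents that add atoms: none
Why: Enol lactonisation of a 3,5-dioxo ester (the C5 enolate oxygen displaces methoxide from the ester, 6-exo-trig) is the standard closure to 4-hydroxy-2-pyrones; DBU gives only the O-nucleophilic monoanion, so carbocyclic Claisen closure, which needs a polyanion, should not compete.

Step 6
Reactants: 9 4-hydroxy-6-[(4-methoxy-2-oxo-2H-pyran-6-yl)methyl]-2H-pyran-2-one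
Product: 10 6,6'-methylenebis(4-methoxy-2H-pyran-2-one)
Conditions: Me2SO4, K2CO3, acetone, reflux
Reagents that add atoms: dimethyl sulfate, COS(=O)(=O)OC
Why: O-methylation of the vinylogous acid with a hard methylating agent and a weak base gives the 4-methoxy-2-pyrone, as for triacetic acid lactone; carbonate is too weak to alkylate the bridging CH2.

Step 7
Reactants: 11 orcinol
Product: 13 1-(2,4-dihydroxy-6-methylphenyl)ethan-1-one, via ketiminium chloride 12 (not isolated)
Conditions: MeCN, ZnCl2, HCl (g), Et2O, 0 °C; then H2O, reflux
Reagents that add atoms: acetonitrile, CC#N; water, O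
Why: Hoesch acylation; the nitrilium electrophile attacks C4 of orcinol (para to one hydroxyl, ortho to the other) and not the position between the two hydroxyls, and the ketiminium salt is hydrolysed to the ketone.

Step 8
Reactants: 13 1-(2,4-dihydroxy-6-methylphenyl)ethan-1-one
Product: 14 1-(2-hydroxy-4-methoxy-6-methylphenyl)ethan-1-one
Conditions: MeI (1.05 equiv), K2CO3, acetone, rt
Reagents that add atoms: iodomethane, CI
Why: Williamson etherification; the 2-hydroxyl is held in a hydrogen bond to the ketone, so the 4-hydroxyl is alkylated selectively with one equivalent of iodomethane.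

Step 9
Reactants: 14 1-(2-hydroxy-4-methoxy-6-methylphenyl)ethan-1-one; 15 ethyl 3-(trimethylsilyl)propiolate
Product: 16 1-(2-hydroxy-4-methoxy-6-methylphenyl)-5-(trimethylsilyl)pent-4-yne-1,3-dione
Conditions: LiN(SiMe3)2 (3.2 equiv), THF, −78 °C; 15, −78 → −20 °C; 1 M HCl
Reagents that add atoms: none
Why: Crossed Claisen condensation of the phenoxide–enolate dianion with the ynoate ester (first half of a Baker–Venkataraman-type chromone synthesis); the third equivalent of base takes up the acidic β-diketone, and the silyl group blocks the ynoate β-carbon against conjugate addition.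

Step 10
Reactants: 16 1-(2-hydroxy-4-methoxy-6-methylphenyl)-5-(trimethylsilyl)pent-4-yne-1,3-dione
Product: 17 7-methoxy-5-methyl-2-[(trimethylsilyl)ethynyl]-4H-chromen-4-one
Conditions: p-TsOH·H2O (cat.), toluene, 80 °C
Reagents that add atoms: none
Why: Acid-catalysed cyclodehydration of an ortho-hydroxyaryl 1,3-diketone; the phenol adds to the more electrophilic alkynyl ketone (6-exo-trig) and the hemiketal loses water, while the silyl group shields the alkyne terminus from 6-endo attack by the enol oxygen.

Step 11
Reactants: 17 7-methoxy-5-methyl-2-[(trimethylsilyl)ethynyl]-4H-chromen-4-one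
Product: 18 2-ethynyl-7-methoxy-5-methyl-4H-chromen-4-one
Conditions: n-Bu4NF, AcOH, THF, 0 °C
Reagents that add atoms: none
Why: Fluoride-induced protodesilylation of an alkynylsilane; the acetic acid buffer keeps the medium from becoming basic enough to add nucleophiles to the electron-poor alkyne or to open the chromone.

Step 12
Reactants: 18 2-ethynyl-7-methoxy-5-methyl-4H-chromen-4-one
Product: 19 7-methoxy-5-methyl-2-[(4,4,5,5-tetramethyl-1,3,2-dioxaborolan-2-yl)ethynyl]-4H-chromen-4-one
Conditions: LiN(SiMe3)2, THF, −78 °C; iPrOBpin, −78 °C; HCl in Et2O, −78 °C → rt; filtered and used without chromatography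
Reagents that add atoms: 2-isopropoxy-4,4,5,5-tetramethyl-1,3,2-dioxaborolane, CC(C)OB1OC(C)(C)C(C)(C)O1
Why: Standard alkynylboronic ester synthesis: the non-nucleophilic amide removes the acidic alkyne proton without adding to the chromone, the acetylide is trapped as a borate complex, and anhydrous HCl releases the pinacol ester.

Step 13
Reactants: 19 7-methoxy-5-methyl-2-[(4,4,5,5-tetramethyl-1,3,2-dioxaborolan-2-yl)ethynyl]-4H-chromen-4-one; 10 6,6'-methylenebis(4-methoxy-2H-pyran-2-one)
Product: 21 7-methoxy-2-[4-methoxy-2-[(4-methoxy-2-oxo-2H-pyran-6-yl)methyl]-6-(4,4,5,5-tetramethyl-1,3,2-dioxaborolan-2-yl)phenyl]-5-methyl-4H-chromen-4-one, via bridged bicyclic lactone 20 (not isolated)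
Conditions: 10 (3 equiv), 1,2-dichlorobenzene, 180 °C, sealed tube, argon
Reagents that add atoms: none
Why: One 4-methoxy-2-pyrone ring of 10 acts as an electron-rich diene through C3 and C6 and adds to the acceptor-substituted alkyne of 19 in a thermal, concerted but asynchronous [4+2] cycloaddition; the bridged lactone 20 then loses CO2 in a retro-[4+2] step and aromatises to 21. The closest known reaction type is the Diels–Alder/retro-Diels–Alder sequence of 2-pyrones with alkynylboronic esters, which gives arylboronates, together with the additions of 4-methoxy-6-alkyl-2-pyrones to acceptor alkynes. Ring C is closed in an intermolecular [4+2] mode, a four-carbon unit (pyrone C3 to C6) and a two-carbon unit (the alkyne) giving the six-membered ring with both new bonds, C2'–C3' and C1'–C6', formed in the same step, and the CO2 extrusion makes the closure irreversible. No stereocentre is created in 21: the two bridgeheads of 20 arise as a racemic pair whose relative configuration is fixed by the bicycle, and both become sp2 carbons. The step needs regiocontrol, and three features point the same way: pyrone C3 is the β-carbon of the enol ether and the more nucleophilic diene terminus, the boron-bearing alkyne carbon is the electrophilic δ-position of the O=C4–C3=C2–C≡C chain of the chromone, and the unsubstituted C3 is the less hindered partner for the carbon that carries the pinacol boronate, so the chromone should end up beside the CH2 arm. Site selectivity is not needed because the two rings of 10 are identical, and the excess of 10 keeps the remaining pyrone of 21 from adding a second alkyne. Chemoselectivity rests on the alkyne being a better 2π partner than the donor-substituted C2=C3 bond of the chromone, and the dry aprotic medium keeps the C(sp)–B bond intact until it has become the more robust aryl C–B bond.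

Step 14
Reactants: 21 7-methoxy-2-[4-methoxy-2-[(4-methoxy-2-oxo-2H-pyran-6-yl)methyl]-6-(4,4,5,5-tetramethyl-1,3,2-dioxaborolan-2-yl)phenyl]-5-methyl-4H-chromen-4-one
Product: 22 2-[2-hydroxy-4-methoxy-6-[(4-methoxy-2-oxo-2H-pyran-6-yl)methyl]phenyl]-7-methoxy-5-methyl-4H-chromen-4-one
Conditions: NaBO3·4H2O, THF/H2O, rt
Reagents that add atoms: sodium perborate (NaBO3·4H2O), [Na+].[O-]OB=O
Why: Oxidation of an arylboronic ester by peroxoborate (1,2-shift of the aryl group from boron to oxygen, then hydrolysis of the borate) puts the hydroxyl exactly where boron stood; the mild, weakly basic medium should spare the chromone and the pyrone lactone.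

Step 15
Reactants: 22 2-[2-hydroxy-4-methoxy-6-[(4-methoxy-2-oxo-2H-pyran-6-yl)methyl]phenyl]-7-methoxy-5-methyl-4H-chromen-4-one
Product: 23 7-hydroxy-2-[2,4-dihydroxy-6-[(4-hydroxy-2-oxo-2H-pyran-6-yl)methyl]phenyl]-5-methyl-4H-chromen-4-one
Conditions: BBr3 (excess), CH2Cl2, −78 °C → rt; then H2O, 0 °C
Reagents that add atoms: none
Why: Lewis-acid ether cleavage: BBr3 binds each ether oxygen (for the pyrone, the lactone carbonyl of the vinylogous ester) and bromide removes the methyl group by SN2; the three O–CH3 bonds are the only cleavable ones, and water releases the hydroxyls from their borates.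

## Compound list

1 | methyl acetoacetate | CC(=O)CC(=O)OC | starting material
2 | methyl 3-(trimethylsilyloxy)but-2-enoate (mixture of double-bond isomers) | CC(O[Si](C)(C)C)=CC(=O)OC | intermediate
3 | 1-methoxy-1,3-bis(trimethylsilyloxy)buta-1,3-diene (Chan's diene, ketene acetal geometry not defined) | C=C(O[Si](C)(C)C)C=C(OC)O[Si](C)(C)C | intermediate
4 | 4-methoxy-6-methyl-2H-pyran-2-one | COc1cc(C)oc(=O)c1 | starting material
5 | (4-methoxy-2-oxo-2H-pyran-6-yl)acetic acid | COc1cc(=O)oc(CC(=O)O)c1 | intermediate
6 | (4-methoxy-2-oxo-2H-pyran-6-yl)acetyl chloride | COc1cc(=O)oc(CC(=O)Cl)c1 | intermediate (not isolated)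
7 | methyl 6-(4-methoxy-2-oxo-2H-pyran-6-yl)-5-oxo-3-(trimethylsilyloxy)hex-2-enoate (mixture of double-bond isomers) | COC(=O)C=C(CC(=O)Cc1cc(OC)cc(=O)o1)O[Si](C)(C)C | intermediate (not isolated)
8 | methyl 6-(4-methoxy-2-oxo-2H-pyran-6-yl)-3,5-dioxohexanoate | COC(=O)CC(=O)CC(=O)Cc1cc(OC)cc(=O)o1 | intermediate
9 | 4-hydroxy-6-[(4-methoxy-2-oxo-2H-pyran-6-yl)methyl]-2H-pyran-2-one | COc1cc(=O)oc(Cc2cc(O)cc(=O)o2)c1 | intermediate
10 | 6,6'-methylenebis(4-methoxy-2H-pyran-2-one) | COc1cc(=O)oc(Cc2cc(OC)cc(=O)o2)c1 | intermediate
11 | orcinol (5-methylbenzene-1,3-diol) | Cc1cc(O)cc(O)c1 | starting material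
12 | 1-(2,4-dihydroxy-6-methylphenyl)ethan-1-iminium chloride | CC(=[NH2+])c1c(C)cc(O)cc1O.[Cl-] | intermediate (not isolated)
13 | 1-(2,4-dihydroxy-6-methylphenyl)ethan-1-one | CC(=O)c1c(C)cc(O)cc1O | intermediate
14 | 1-(2-hydroxy-4-methoxy-6-methylphenyl)ethan-1-one | CC(=O)c1c(C)cc(OC)cc1O | intermediate
15 | ethyl 3-(trimethylsilyl)propiolate | CCOC(=O)C#C[Si](C)(C)C | starting material
16 | 1-(2-hydroxy-4-methoxy-6-methylphenyl)-5-(trimethylsilyl)pent-4-yne-1,3-dione | COc1cc(C)c(C(=O)CC(=O)C#C[Si](C)(C)C)c(O)c1 | intermediate
17 | 7-methoxy-5-methyl-2-[(trimethylsilyl)ethynyl]-4H-chromen-4-one | COc1cc(C)c2c(c1)oc(C#C[Si](C)(C)C)cc2=O | intermediate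
18 | 2-ethynyl-7-methoxy-5-methyl-4H-chromen-4-one | COc1cc(C)c2c(c1)oc(C#C)cc2=O | intermediate
19 | 7-methoxy-5-methyl-2-[(4,4,5,5-tetramethyl-1,3,2-dioxaborolan-2-yl)ethynyl]-4H-chromen-4-one | COc1cc(C)c2c(c1)oc(C#CB1OC(C)(C)C(C)(C)O1)cc2=O | intermediate
20 | 7-methoxy-2-[5-methoxy-1-[(4-methoxy-2-oxo-2H-pyran-6-yl)methyl]-3-oxo-8-(4,4,5,5-tetramethyl-1,3,2-dioxaborolan-2-yl)-2-oxabicyclo[2.2.2]octa-5,7-dien-7-yl]-5-methyl-4H-chromen-4-one (racemic; bridgehead C1 bears the pyronylmethyl group, bridgehead C4 bears hydrogen; one enantiomer drawn) | O=C1O[C@@]2(Cc3cc(OC)cc(=O)o3)C=C(OC)[C@@H]1C(B1OC(C)(C)C(C)(C)O1)=C2c1cc(=O)c2c(C)cc(OC)cc2o1 | intermediate (not isolated)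
21 | 7-methoxy-2-[4-methoxy-2-[(4-methoxy-2-oxo-2H-pyran-6-yl)methyl]-6-(4,4,5,5-tetramethyl-1,3,2-dioxaborolan-2-yl)phenyl]-5-methyl-4H-chromen-4-one | COc1cc(C)c2c(c1)oc(-c1c(B3OC(C)(C)C(C)(C)O3)cc(OC)cc1Cc1cc(OC)cc(=O)o1)cc2=O | intermediate
22 | 2-[2-hydroxy-4-methoxy-6-[(4-methoxy-2-oxo-2H-pyran-6-yl)methyl]phenyl]-7-methoxy-5-methyl-4H-chromen-4-one | COc1cc(C)c2c(c1)oc(-c1c(O)cc(OC)cc1Cc1cc(OC)cc(=O)o1)cc2=O | intermediate
23 | 7-hydroxy-2-[2,4-dihydroxy-6-[(4-hydroxy-2-oxo-2H-pyran-6-yl)methyl]phenyl]-5-methyl-4H-chromen-4-one | Cc1cc(O)cc2oc(-c3c(O)cc(O)cc3Cc3cc(O)cc(=O)o3)cc(=O)c12 | target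

## Step count and least certain steps

Total: 15 steps. Longest linear sequence: 9 steps (orcinol 11 to 23, steps 7 to 15). The bis-pyrone branch (steps 1 to 6) joins at step 13.

**Step 13 (key step).** The most likely failure is loss of regiocontrol. The boronate is itself a weak π-acceptor that polarises the triple bond in the sense opposite to the chromone, so the two orientations of 19 on the pyrone may compete, and the long heating gives protodeboronation time to intervene.

The fallback replaces boron by a marker that polarises the alkyne in the same sense as the chromone. It sets out from 18. Bromination of the alkyne C–H with N-bromosuccinimide and catalytic AgNO3 in acetone should give 2-(bromoethynyl)-7-methoxy-5-methyl-4H-chromen-4-one F1. Heated with an excess of 10 in 1,2-dichlorobenzene, this donor–acceptor alkyne should pass through the racemic bridged lactone 2-[8-bromo-5-methoxy-1-[(4-methoxy-2-oxo-2H-pyran-6-yl)methyl]-3-oxo-2-oxabicyclo[2.2.2]octa-5,7-dien-7-yl]-7-methoxy-5-methyl-4H-chromen-4-one F2 to the aryl bromide 2-[2-bromo-4-methoxy-6-[(4-methoxy-2-oxo-2H-pyran-6-yl)methyl]phenyl]-7-methoxy-5-methyl-4H-chromen-4-one F3. Miyaura borylation of F3 with B2pin2, PdCl2(dppf) and KOAc in dioxane returns to the route at 21.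

**Step 12.** The most likely failure is loss of the boryl group by protonolysis during the HCl quench and isolation. The C(sp)–B bond of an electron-poor alkynyl pinacol ester is labile towards traces of water and silica.

The fallback sets out from 18 and stores the boron as a tetracoordinate salt. The acetylide is trapped with B(OMe)3 and treated with aqueous KHF2 to give potassium trifluoro[(7-methoxy-5-methyl-4-oxo-4H-chromen-2-yl)ethynyl]borate F4, a crystalline, water-stable solid. Just before the cycloaddition, F4 is converted with pinacol and Me3SiCl in dry MeCN into 19, whose filtered solution is used directly. The route is rejoined at 19.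

**Step 9 (with consequences for step 10).** The most likely failure is conjugate addition of the enolate or phenoxide to the ynoate, or cyclisation of the diketone dianion onto the triple bond, in place of clean C-acylation.

The fallback builds the alkyne from a chromone-2-carboxylate and sets out from 14.
- Claisen condensation with diethyl oxalate (NaOEt, EtOH) and acid cyclisation give ethyl 7-methoxy-5-methyl-4-oxo-4H-chromene-2-carboxylate F5.
- Chemoselective reduction of the activated ester with NaBH4 in MeOH at 0 °C gives 2-(hydroxymethyl)-7-methoxy-5-methyl-4H-chromen-4-one F6.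
- Oxidation with Dess–Martin periodinane gives 7-methoxy-5-methyl-4-oxo-4H-chromene-2-carbaldehyde F7.
- Homologation with the Ohira–Bestmann reagent (K2CO3, MeOH) rejoins the route at 18, bypassing 16 and 17.

**Step 15.** The most likely failure is incomplete cleavage. The chromone C7 ether and the vinylogous ester have oxygens of low Lewis basicity, and forcing the reaction with more BBr3 and heat may degrade the hydroxypyrone.

The fallback divides the work between two mechanisms and sets out from 22. Nucleophilic demethylation with LiCl in DMF at 130 °C should remove the two methyl groups whose oxygens are good leaving groups (the pyrone ether and the C7 ether para to the ketone). This gives 7-hydroxy-2-[2-hydroxy-6-[(4-hydroxy-2-oxo-2H-pyran-6-yl)methyl]-4-methoxyphenyl]-5-methyl-4H-chromen-4-one F8. The single remaining electron-rich aryl ether is then cleaved with a small excess of BBr3 at low temperature, which ends at 23.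

## Further compounds

F1 | step 13 | 2-(bromoethynyl)-7-methoxy-5-methyl-4H-chromen-4-one | COc1cc(C)c2c(c1)oc(C#CBr)cc2=O
F2 | step 13 | 2-[8-bromo-5-methoxy-1-[(4-methoxy-2-oxo-2H-pyran-6-yl)methyl]-3-oxo-2-oxabicyclo[2.2.2]octa-5,7-dien-7-yl]-7-methoxy-5-methyl-4H-chromen-4-one (racemic, one enantiomer drawn) | O=C1O[C@@]2(Cc3cc(OC)cc(=O)o3)C=C(OC)[C@@H]1C(Br)=C2c1cc(=O)c2c(C)cc(OC)cc2o1
F3 | step 13 | 2-[2-bromo-4-methoxy-6-[(4-methoxy-2-oxo-2H-pyran-6-yl)methyl]phenyl]-7-methoxy-5-methyl-4H-chromen-4-one | COc1cc(C)c2c(c1)oc(-c1c(Br)cc(OC)cc1Cc1cc(OC)cc(=O)o1)cc2=O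
F4 | step 12 | potassium trifluoro[(7-methoxy-5-methyl-4-oxo-4H-chromen-2-yl)ethynyl]borate | COc1cc(C)c2c(c1)oc(C#C[B-](F)(F)F)cc2=O.[K+]
F5 | step 9 | ethyl 7-methoxy-5-methyl-4-oxo-4H-chromene-2-carboxylate | CCOC(=O)c1cc(=O)c2c(C)cc(OC)cc2o1
F6 | step 9 | 2-(hydroxymethyl)-7-methoxy-5-methyl-4H-chromen-4-one | COc1cc(C)c2c(c1)oc(CO)cc2=O
F7 | step 9 | 7-methoxy-5-methyl-4-oxo-4H-chromene-2-carbaldehyde | COc1cc(C)c2c(c1)oc(C=O)cc2=O
F8 | step 15 | 7-hydroxy-2-[2-hydroxy-6-[(4-hydroxy-2-oxo-2H-pyran-6-yl)methyl]-4-methoxyphenyl]-5-methyl-4H-chromen-4-one | Cc1cc(O)cc2oc(-c3c(O)cc(OC)cc3Cc3cc(O)cc(=O)o3)cc(=O)c12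
A1 | alternative 1 | 1-[2,4-dimethoxy-6-[(4-methoxy-2-oxo-2H-pyran-6-yl)methyl]phenyl]hexa-1,4-diyn-3-one | CC#CC(=O)C#Cc1c(OC)cc(OC)cc1Cc1cc(OC)cc(=O)o1
A2 | alternative 1 | 1,3-dimethoxy-1-(trimethylsilyloxy)buta-1,3-diene | COC(=C)C=C(OC)O[Si](C)(C)C
A3 | alternative 1 | 6-[2-[3-(2-hydroxy-4-methoxy-6-methylphenyl)-3-oxoprop-1-yn-1-yl]-3,5-dimethoxybenzyl]-4-methoxy-2H-pyran-2-one | COc1cc(C)c(C(=O)C#Cc2c(OC)cc(OC)cc2Cc2cc(OC)cc(=O)o2)c(O)c1
A4 | alternative 2 | tert-butyl 6-[2-[3-(2-hydroxy-4-methoxy-6-methylphenyl)-3-oxoprop-1-yn-1-yl]-3,5-dimethoxyphenyl]-3-oxohex-4-ynoate | COc1cc(C)c(C(=O)C#Cc2c(OC)cc(OC)cc2CC#CC(=O)CC(=O)OC(C)(C)C)c(O)c1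
A5 | alternative 2 | 2-[2-[(4-hydroxy-2-oxo-2H-pyran-6-yl)methyl]-4,6-dimethoxyphenyl]-7-methoxy-5-methyl-4H-chromen-4-one | COc1cc(C)c2c(c1)oc(-c1c(OC)cc(OC)cc1Cc1cc(O)cc(=O)o1)cc2=O
A6 | alternative 3 | 7-methoxy-2-[3-(4-methoxy-2-oxo-2H-pyran-6-yl)prop-1-yn-1-yl]-5-methyl-4H-chromen-4-one | COc1cc(C)c2c(c1)oc(C#CCc1cc(OC)cc(=O)o1)cc2=O
A7 | alternative 3 | 2-[2-hydroxy-4-methoxy-6-[(4-methoxy-2-oxo-2H-pyran-6-yl)methyl]phenyl]-7-methoxy-5-methyl-4H-chromen-4-one | COc1cc(C)c2c(c1)oc(-c1c(O)cc(OC)cc1Cc1cc(OC)cc(=O)o1)cc2=O
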